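Ring A is the 2-pyranone. Ring B is the benzene, labelled B1 (CH2 bridge), B2 (OH), B3 (prenyl), B4 (OH), B5 (isobutyryl), B6 (OH).
Enabling feature: ring B has oxygen on B2, B4 and B6 and carbon substituents on B1, B3 and B5. B4–B3–B2–B1 is therefore a 2-prenyl β-keto ester (ester carbon B4, ketone carbon B2) at the bis(silyl enol ether) level, and B6–B5 is a β-alkoxy ynone.
Cuts, in order: the O–ethyl bond of a B6 ether; B1–B6 and B4–B5 together (retro-[4+2]); the B2–B3 acyl bond; the ring A C3–CH2 bond (retro-Michael); the ring A lactone C–O bond and the acyl bond of its triketide.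
Forward: ring A closes first by lactonisation. Its C3 is extended by three carbons and then by a prenylated two-carbon unit, ring B closes by benzannulation, and the ether is cleaved last.
Stereochemistry: the target has no stereocentre and no E/Z alkene. Only the (3Z) geometry of the diene matters, and allylic strain sets it during enol silylation.

Key step: step 9

Assumption: the prenylated β-keto ester is drawn as its open keto form, and its enol and cyclic hemiketal tautomers should converge on the same silylated diene. The ketene acetal double bond of that diene is drawn Z, but its geometry has no consequence because that carbon becomes aromatic.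

Step 1
Reactants: 1 methyl 3-oxopentanoate; 2 N-methoxy-N-methylpropanamide
Product: 4 methyl 4-methyl-3,5-dioxoheptanoate (racemic and labile at C4), via dilithium dianion 3 (not isolated)
Conditions: lithium diisopropylamide (2.1 equiv), THF, −78 to 0 °C; 2, −78 to 0 °C; aq. HCl
Reagents that add atoms: lithium diisopropylamide, [Li+].CC(C)[N-]C(C)C (supplies only the lithium of 3; none of its atoms stays in 4)
Why: γ-Acylation of a β-keto ester dianion combined with the Weinreb ketone synthesis: in 3 the carbanion formed last (C4) is the most nucleophilic site, and the chelated tetrahedral adduct survives until the quench, so neither over-addition nor proton transfer to the more acidic product interferes; the new C4 centre is racemic and disappears in step 2.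

Step 2
Reactants: 4 methyl 4-methyl-3,5-dioxoheptanoate
Product: 5 6-ethyl-4-hydroxy-5-methyl-2H-pyran-2-one (ring A)
Conditions: DBU (1 equiv), toluene, reflux; aq. HCl
Reagents that add atoms: none
Why: Base-induced enol lactonisation of a 3,5-dioxo ester (intramolecular acyl substitution, 6-exo-trig): the C5 enolate oxygen displaces methoxide from the ester, and the conjugated 4-hydroxy-2-pyranone, held as its DBU salt, is the thermodynamic sink.

Step 3
Reactants: 5 6-ethyl-4-hydroxy-5-methyl-2H-pyran-2-one; 6 methyl acrylate
Product: 8 3-(6-ethyl-4-hydroxy-5-methyl-2-oxo-2H-pyran-3-yl)propanoic acid, via methyl ester 7 (not isolated)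
Conditions: 6 (1.5 equiv), DBU (0.3 equiv), THF, 60 °C; then LiOH (4 equiv), H2O, rt; aq. HCl to pH 2
Reagents that add atoms: lithium hydroxide, [Li+].[OH-] (its oxygen ends in the carboxyl group of 8)
Why: Michael addition of a cyclic vinylogous acid to an acrylate, as practised with cyclohexane-1,3-diones, occurs at C3 because it is the only unsubstituted nucleophilic carbon of ring A and O-addition is reversible, and the following saponification spares the lactone because ring A is present as its unreactive 4-oxide anion.

Step 4
Reactants: 9 dimethyl malonate; 10 1-bromo-3-methylbut-2-ene (prenyl bromide)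
Product: 11 dimethyl 2-(3-methylbut-2-en-1-yl)malonate
Conditions: 9 (1.2 equiv), NaH (1.0 equiv), THF, 0 °C; 10, 0 °C to rt
Reagents that add atoms: none
Why: Malonic ester synthesis: the deprotonated malonate displaces bromide from the primary allylic halide in an SN2 reaction, and the slight excess of 9 suppresses a second alkylation.

Step 5
Reactants: 11 dimethyl 2-(3-methylbut-2-en-1-yl)malonate
Product: 12 2-(methoxycarbonyl)-5-methylhex-4-enoic acid (racemic)
Conditions: KOH (1.0 equiv), MeOH, 0 °C to rt; aq. HCl
Reagents that add atoms: potassium hydroxide, [K+].[OH-] (its oxygen ends in the carboxyl group of 12)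
Why: Monosaponification of a malonic diester with one equivalent of hydroxide should stop after one ester because the carboxylate formed first shields the remaining ester by charge repulsion; the stereocentre is racemic and is lost later.

Step 6
Reactants: 8 3-(6-ethyl-4-hydroxy-5-methyl-2-oxo-2H-pyran-3-yl)propanoic acid; 12 2-(methoxycarbonyl)-5-methylhex-4-enoic acid
Product: 14 methyl 2-[3-(6-ethyl-4-hydroxy-5-methyl-2-oxo-2H-pyran-3-yl)propanoyl]-5-methylhex-4-enoate (racemic and labile at C2), via acyl imidazolide 13 (not isolated)
Conditions: 8, 1,1'-carbonyldiimidazole (1.2 equiv), THF, rt; then pre-stirred 12 (2 equiv), MgCl2 (2.5 equiv), Et3N (5 equiv), MeCN–THF, rt to 40 °C; aq. citric acid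
Reagents that add atoms: 1,1'-carbonyldiimidazole, O=C(n1ccnc1)n1ccnc1 (supplies only the imidazolyl group of 13; none of its atoms stays in 14)
Why: Decarboxylative Claisen condensation of a malonic half-ester with an acyl imidazolide (Masamune–Brooks type, also established for 2-substituted half-esters): MgCl2/Et3N enolises 12 softly, its α-carbon is acylated by 13 and CO2 is lost, so the prenyl group arrives with the two-carbon unit and no alkylation has to be run beside the acidic ring A hydroxyl; the new C2 centre is racemic and is erased in step 8.

Step 7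
Reactants: 15 ethoxyacetylene; 16 N-methoxy-N,2-dimethylpropanamide
Product: 18 1-ethoxy-4-methylpent-1-yn-3-one, via lithium ethoxyacetylide 17 (not isolated)
Conditions: n-BuLi (1.0 equiv), THF, −78 °C; 16, −78 to 0 °C; inverse quench into cold 0.5 M aq. HCl–Et2O
Reagents that add atoms: n-butyllithium, [Li]CCCC (supplies only the lithium of 17; none of its atoms stays in 18)
Why: Weinreb ketone synthesis with a lithium acetylide: the stable chelated adduct prevents a second addition, and the cold acidic inverse quench protonates the released N,O-dimethylhydroxylamine before it can add to the push-pull alkyne.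

Step 8
Reactants: 14 methyl 2-[3-(6-ethyl-4-hydroxy-5-methyl-2-oxo-2H-pyran-3-yl)propanoyl]-5-methylhex-4-enoate
Product: 19 (1Z,3Z)-1-methoxy-2-(3-methylbut-2-en-1-yl)-1,3-bis(trimethylsilyloxy)-4-[(6-ethyl-5-methyl-2-oxo-4-trimethylsilyloxy-2H-pyran-3-yl)methyl]buta-1,3-diene (diene numbering: C1 ketene acetal carbon, C4 the CH terminus)
Conditions: Et3N (5 equiv), then Me3SiOTf (3.5 equiv), Et2O, 0 °C to rt; pentane, removal of the salt phase under argon, concentration; used crude at once
Reagents that add atoms: trimethylsilyl trifluoromethanesulfonate, C[Si](C)(C)OS(=O)(=O)C(F)(F)F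
Why: Exhaustive soft enolisation with Me3SiOTf/Et3N, the direct route from 1,3-dicarbonyl compounds to 1,3-bis(silyloxy)dienes: Et3N first ionises the ring A hydroxyl, which keeps the chain ketone open and is silylated at once, the keto ester is then silylated on both oxygens, and allylic strain against the fully substituted C2 places the CH2–ring A arm cis to the C3 silyloxy group, that is (3Z).

Step 9
Reactants: 19 the tris(trimethylsilyl) diene; 18 1-ethoxy-4-methylpent-1-yn-3-one
Product: 22 3-{[2-ethoxy-4,6-dihydroxy-3-(2-methylpropanoyl)-5-(3-methylbut-2-en-1-yl)phenyl]methyl}-6-ethyl-4-hydroxy-5-methyl-2H-pyran-2-one, via cyclohexadiene cycloadduct 20 (not isolated), via aryl silyl ether 21 (not isolated)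
Conditions: 18 (1.3 equiv), toluene (1 M), 80 °C, argon; then THF–10% aq. citric acid, rt
Reagents that add atoms: none
Why: Proposed new method: the ketene acetal diene 19 has its largest HOMO coefficient at C4 and the push-pull alkyne 18 its largest LUMO coefficient at the ethoxy-bearing carbon, so an asynchronous [4+2] cycloaddition (at the stepwise limit a Mukaiyama–Michael addition followed by attack of the allenol ether carbon on the silyloxy-oxocarbenium carbon C1) joins C4 to that carbon (B1–B6) and C1 to the acyl-bearing carbon (B4–B5) to give 20. The closest known reaction type is the Diels–Alder reaction and aromatisation of 1-alkoxy-1,3-bis(silyloxy)buta-1,3-dienes with acetylenic ketones and esters to give resorcinols, and what is untested here is the donor substituent on the alkyne together with the fully substituted diene. Ring B closes as a six-membered carbocycle through the suprafacial six-electron transition state, which in the stepwise description is a 6-(enolexo)-exo-trig closure. Adduct 20 expels methoxytrimethylsilane from its mixed ketal carbon C1 and the resulting cyclohexadienone tautomerises through loss of the C4 hydrogen to phenol 21, so the two sp3 centres of 20 are transient and no stereocentre has to be controlled. The step needs regioselectivity (acyl group between two oxygens), which the matched polarity of both partners secures, and chemoselectivity for the open-chain diene over the ring A diene, which the far higher nucleophilicity of the ketene acetal and the full substitution of ring A secure. The (3Z) geometry keeps the CH2–ring A arm on the outside of the s-cis diene, and 80 °C stays below the range in which ethyl ynol ethers fragment to ketene and ethylene.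

Step 10
Reactants: 22 the B6 ethyl ether
Product: 23 3-{[2,4,6-trihydroxy-3-(2-methylpropanoyl)-5-(3-methylbut-2-en-1-yl)phenyl]methyl}-6-ethyl-4-hydroxy-5-methyl-2H-pyran-2-one (target)
Conditions: MgI2 (4 equiv), Et2O–toluene, 70 °C; cold 0.5 M aq. HCl
Reagents that add atoms: none
Why: Chelation-assisted dealkylation of an aryl alkyl ether ortho to a ketone: magnesium held between the ketone oxygen and the ethoxy oxygen turns the phenoxide into a leaving group for SN2 attack of iodide at the ethyl CH2, the reagent is known to spare prenyl chains beside free phenols, and 22 contains no other alkyl–oxygen bond.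

Compound list
1 | methyl 3-oxopentanoate | CCC(=O)CC(=O)OC | starting material
2 | N-methoxy-N-methylpropanamide | CCC(=O)N(C)OC | starting material
3 | dilithium dianion of methyl 3-oxopentanoate | CC=C([O-])C=C([O-])OC.[Li+].[Li+] | intermediate
4 | methyl 4-methyl-3,5-dioxoheptanoate (racemic) | CCC(=O)C(C)C(=O)CC(=O)OC | intermediate
5 | 6-ethyl-4-hydroxy-5-methyl-2H-pyran-2-one | CCc1oc(=O)cc(O)c1C | intermediate
6 | methyl acrylate | C=CC(=O)OC | starting material
7 | methyl 3-(6-ethyl-4-hydroxy-5-methyl-2-oxo-2H-pyran-3-yl)propanoate | CCc1oc(=O)c(CCC(=O)OC)c(O)c1C | intermediate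
8 | 3-(6-ethyl-4-hydroxy-5-methyl-2-oxo-2H-pyran-3-yl)propanoic acid | CCc1oc(=O)c(CCC(=O)O)c(O)c1C | intermediate
9 | dimethyl malonate | COC(=O)CC(=O)OC | starting material
10 | 1-bromo-3-methylbut-2-ene | CC(C)=CCBr | starting material
11 | dimethyl 2-(3-methylbut-2-en-1-yl)malonate | COC(=O)C(CC=C(C)C)C(=O)OC | intermediate
12 | 2-(methoxycarbonyl)-5-methylhex-4-enoic acid (racemic) | COC(=O)C(CC=C(C)C)C(=O)O | intermediate
13 | 6-ethyl-4-hydroxy-3-[3-(imidazol-1-yl)-3-oxopropyl]-5-methyl-2H-pyran-2-one | CCc1oc(=O)c(CCC(=O)n2ccnc2)c(O)c1C | intermediate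
14 | methyl 2-[3-(6-ethyl-4-hydroxy-5-methyl-2-oxo-2H-pyran-3-yl)propanoyl]-5-methylhex-4-enoate (racemic) | CCc1oc(=O)c(CCC(=O)C(CC=C(C)C)C(=O)OC)c(O)c1C | intermediate
15 | ethoxyacetylene | CCOC#C | starting material
16 | N-methoxy-N,2-dimethylpropanamide | CC(C)C(=O)N(C)OC | starting material
17 | lithium ethoxyacetylide | CCOC#[C-].[Li+] | intermediate
18 | 1-ethoxy-4-methylpent-1-yn-3-one | CCOC#CC(=O)C(C)C | intermediate
19 | (1Z,3Z)-1-methoxy-2-(3-methylbut-2-en-1-yl)-1,3-bis(trimethylsilyloxy)-4-[(6-ethyl-5-methyl-2-oxo-4-trimethylsilyloxy-2H-pyran-3-yl)methyl]buta-1,3-diene | CO/C(O[Si](C)(C)C)=C(CC=C(C)C)/C(O[Si](C)(C)C)=C/Cc1c(O[Si](C)(C)C)c(C)c(CC)oc1=O | intermediate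
20 | cyclohexa-1,4-diene cycloadduct (both sp3 centres transient, configuration undefined) | COC1(O[Si](C)(C)C)C(CC=C(C)C)=C(O[Si](C)(C)C)C(Cc2c(O[Si](C)(C)C)c(C)c(CC)oc2=O)C(OCC)=C1C(=O)C(C)C | intermediate
21 | aromatised bis(trimethylsilyl) ether (B2 and ring A oxygens silylated, B4 phenol free) | CCOc1c(C(=O)C(C)C)c(O)c(CC=C(C)C)c(O[Si](C)(C)C)c1Cc1c(O[Si](C)(C)C)c(C)c(CC)oc1=O | intermediate
22 | 3-{[2-ethoxy-4,6-dihydroxy-3-(2-methylpropanoyl)-5-(3-methylbut-2-en-1-yl)phenyl]methyl}-6-ethyl-4-hydroxy-5-methyl-2H-pyran-2-one | CCOc1c(C(=O)C(C)C)c(O)c(CC=C(C)C)c(O)c1Cc1c(O)c(C)c(CC)oc1=O | intermediate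
23 | 3-{[2,4,6-trihydroxy-3-(2-methylpropanoyl)-5-(3-methylbut-2-en-1-yl)phenyl]methyl}-6-ethyl-4-hydroxy-5-methyl-2H-pyran-2-one | CCc1oc(=O)c(Cc2c(O)c(CC=C(C)C)c(O)c(C(=O)C(C)C)c2O)c(O)c1C | target

Total step count: 10. Longest linear sequence: 7 steps (1, 2, 3, 6, 8, 9, 10).

Steps most likely to fail

Step 9. The crowded diene and the donor-deactivated alkyne may not combine before the diene is protodesilylated. The reaction may also stop after the first C–C bond, or heating may fragment the ynol ether. The fallback gives up the benzannulation for the known methylene-bridge assembly of phloroglucinol–pyranone dimers; it sets out from 5 and returns at 23. Friedel–Crafts acylation of phloroglucinol with isobutyryl chloride and AlCl3 gives 2-methyl-1-(2,4,6-trihydroxyphenyl)propan-1-one F1. C-prenylation with 10 in cold aqueous KOH gives 2-methyl-1-[2,4,6-trihydroxy-3-(3-methylbut-2-en-1-yl)phenyl]propan-1-one F2. Separately, 5 and dimethylmethylideneammonium iodide give the Mannich base 3-[(dimethylamino)methyl]-6-ethyl-4-hydroxy-5-methyl-2H-pyran-2-one F3. On warming with F2, F3 loses dimethylamine, and the ring A methide thus formed is captured by the one free ring carbon of F2 to give 23.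

Step 10. Iodide attack at the ethyl group may be slow because the ketone is already engaged by the neighbouring B4 phenol. Long heating with a Lewis acid invites cyclisation of the prenyl chain onto an ortho phenol. The fallback changes the ether carried through the key step rather than the cleaving reagent; it sets out from 16, uses 19 unchanged and returns at 23. Chloroacetaldehyde dimethyl acetal and LiNEt2 (3 equiv) give lithium methoxyacetylide F4. Acylation of F4 with 16 gives 1-methoxy-4-methylpent-1-yn-3-one F5, an ynol ether that cannot undergo the retro-ene fragmentation. Cycloaddition with 19 as in step 9 passes through the methoxy cycloadduct F6 and the aromatised bis(trimethylsilyl) ether F7 to the B6 methyl ether F8. The methyl group of F8 is far more open to SN2 attack, and MgI2 removes it under the milder conditions already established for prenylated ortho-acyl aryl methyl ethers, giving 23.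

Step 8. Silylation may stall at the first enol ether because Et3N cannot remove the γ-proton of the hindered tetrasubstituted enoate. The ethyl group of ring A may be enolised in competition. The diene may also lose geometry or hydrolyse during handling. The fallback replaces soft enolisation with a two-stage hard enolisation; it sets out from 14 and returns at 19. Me3SiCl and Et3N silylate the ring A hydroxyl and the keto ester enol to give methyl 2-(3-methylbut-2-en-1-yl)-3-trimethylsilyloxy-5-(6-ethyl-5-methyl-2-oxo-4-trimethylsilyloxy-2H-pyran-3-yl)pent-2-enoate F9, which is freed from salts and concentrated. Kinetic γ-deprotonation with lithium diisopropylamide in THF at −78 °C, followed by O-silylation of the extended enolate with Me3SiCl, gives 19.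

Further compounds
F1 | step 9 | 2-methyl-1-(2,4,6-trihydroxyphenyl)propan-1-one | CC(C)C(=O)c1c(O)cc(O)cc1O
F2 | step 9 | 2-methyl-1-[2,4,6-trihydroxy-3-(3-methylbut-2-en-1-yl)phenyl]propan-1-one | CC(C)C(=O)c1c(O)cc(O)c(CC=C(C)C)c1O
F3 | step 9 | 3-[(dimethylamino)methyl]-6-ethyl-4-hydroxy-5-methyl-2H-pyran-2-one | CCc1oc(=O)c(CN(C)C)c(O)c1C
F4 | step 10 | lithium methoxyacetylide | COC#[C-].[Li+]
F5 | step 10 | 1-methoxy-4-methylpent-1-yn-3-one | COC#CC(=O)C(C)C
F6 | step 10 | methoxy cycloadduct (both sp3 centres transient, configuration undefined) | COC1=C(C(=O)C(C)C)C(OC)(O[Si](C)(C)C)C(CC=C(C)C)=C(O[Si](C)(C)C)C1Cc1c(O[Si](C)(C)C)c(C)c(CC)oc1=O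
F7 | step 10 | aromatised bis(trimethylsilyl) ether of the methoxy series | COc1c(C(=O)C(C)C)c(O)c(CC=C(C)C)c(O[Si](C)(C)C)c1Cc1c(O[Si](C)(C)C)c(C)c(CC)oc1=O
F8 | step 10 | 3-{[4,6-dihydroxy-2-methoxy-3-(2-methylpropanoyl)-5-(3-methylbut-2-en-1-yl)phenyl]methyl}-6-ethyl-4-hydroxy-5-methyl-2H-pyran-2-one | COc1c(C(=O)C(C)C)c(O)c(CC=C(C)C)c(O)c1Cc1c(O)c(C)c(CC)oc1=O
F9 | step 8 | methyl 2-(3-methylbut-2-en-1-yl)-3-trimethylsilyloxy-5-(6-ethyl-5-methyl-2-oxo-4-trimethylsilyloxy-2H-pyran-3-yl)pent-2-enoate (E/Z undefined) | CCc1oc(=O)c(CCC(O[Si](C)(C)C)=C(CC=C(C)C)C(=O)OC)c(O[Si](C)(C)C)c1C
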